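The bicyclic core is numbered C1 (prenylated bridgehead), C5 (side‑chain bridgehead), C6 (CH2), C7 (CH), C8 (CMe2), C9 (bridging ketone). Ring B (C1, C8, C7, C6, C5, C9) hides a cyclobutanone: C9(=O), C1, C8 and C7 form a 3,3‑dimethylcyclobutanone, and C5=C6 is a 1,1‑disubstituted alkene tethered to C1 through C2–C4. Rhodium‑catalysed C–C activation of the strained C9–C7 bond and insertion of this alkene ("cut and sew") should forge C5–C9 and C6–C7 in one operation, closing both six‑membered rings and the C5 quaternary centre. The precursor is a monocyclic pentasubstituted cyclobutanone with a methoxydienone arm. Its ring stereocentres come from (−)‑verbenone, the side‑chain stereocentre from (+)‑limonene oxide.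

Key step: step 11

Remark: commercial (+)‑limonene oxide is a cis/trans mixture at the epoxide; both isomers converge in step 5 and it is used as such.

Step 1
Reactants: 1 (1S,5S)‑(−)‑verbenone
Product: 2 3‑allylverbenone, (1S,5R)‑4,6,6‑trimethyl‑3‑(prop‑2‑en‑1‑yl)bicyclo[3.1.1]hept‑3‑en‑2‑one (same spatial arrangement as 1)
Conditions: KOt‑Bu, allyl bromide, DME, 0 °C to rt
Reagents that add atoms: allyl bromide, C=CCBr
Why: γ‑Deprotonation gives the extended dienolate, which is allylated at the α‑carbon (C3 of verbenone) and reconjugated by the base (α‑alkylation of a vinylogous enolate, as known for verbenone with allylic bromides); no stereocentre is formed.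

Step 2
Reactants: 2 3‑allylverbenone
Product: 3 1‑allylchrysanthenone, (1R,5S)‑2,7,7‑trimethyl‑1‑(prop‑2‑en‑1‑yl)bicyclo[3.1.1]hept‑2‑en‑6‑one
Conditions: hν (350 nm), cyclohexane, rt
Reagents that add atoms: none
Why: The photochemical 1,3‑alkyl shift of the verbenone–chrysanthenone type moves the CMe2 carbon to the allyl‑bearing α‑carbon and creates the cyclobutanone; the new quaternary bridgehead (future C1) is dictated by the bicyclic frame, the CH bridgehead (future C7) is untouched, and long‑wavelength light limits racemising secondary photolysis.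

Step 3
Reactants: 3 1‑allylchrysanthenone
Product: 5 2,2'‑[(1S,3S)‑1‑acetyl‑2,2‑dimethyl‑4‑oxocyclobutane‑1,3‑diyl]diacetaldehyde, via bis‑ozonide 4 (not isolated)
Conditions: O3, CH2Cl2, −78 °C; then Me2S, −78 °C to rt
Reagents that add atoms: ozone, [O-][O+]=O
Why: Ozonolysis with reductive work‑up cleaves the ring alkene (to the acetyl group on future C1 and CH2CHO on future C7, cis because they were bridged) and the allyl group (to CH2CHO on future C1) without touching a stereocentre.

Step 4
Reactants: 5 keto dialdehyde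
Product: 6 (2S,4S)‑2‑acetyl‑3,3‑dimethyl‑2,4‑bis(3‑methylbut‑2‑en‑1‑yl)cyclobutan‑1‑one (prenyl groups trans; ring carbons are C9, C1, C8, C7, the acetyl group is C2/C3)
Conditions: i‑PrPPh3I, n‑BuLi, THF, 0 °C; then 5, −78 °C to 0 °C
Reagents that add atoms: isopropyltriphenylphosphonium iodide, CC(C)[P+](c1ccccc1)(c1ccccc1)c1ccccc1.[I-]
Why: Double Wittig olefination, in which the non‑stabilised ylide should react with the two aldehydes much faster than with the hindered ketones at low temperature, installs both prenyl groups at once and leaves C1 and C7 unchanged.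

Step 5
Reactants: 7 (+)‑limonene oxide, (4R)‑1‑methyl‑4‑(prop‑1‑en‑2‑yl)‑7‑oxabicyclo[4.1.0]heptane
Product: 9 (3R)‑6‑oxo‑3‑(prop‑1‑en‑2‑yl)heptanal, via diol 8 (not isolated)
Conditions: H5IO6, THF/H2O, 0 °C to rt
Reagents that add atoms: water, O
Why: Periodic acid opens the epoxide to the 1,2‑diol and cleaves it (Malaprade glycol cleavage) to the keto aldehyde; the isopropenyl‑bearing stereocentre is not involved.

Step 6
Reactants: 9 keto aldehyde
Product: 10 (5R)‑5‑(prop‑1‑en‑2‑yl)oct‑7‑yn‑2‑one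
Conditions: dimethyl (1‑diazo‑2‑oxopropyl)phosphonate, K2CO3, MeOH, 0 °C to rt
Reagents that add atoms: dimethyl (1‑diazo‑2‑oxopropyl)phosphonate, CC(=O)C(=[N+]=[N-])P(=O)(OC)OC
Why: Seyferth–Gilbert homologation with the Ohira–Bestmann reagent converts only the aldehyde into the terminal alkyne (the methyl ketone is inert under these conditions); the stereocentre is β to the aldehyde and cannot epimerise.

Step 7
Reactants: 10 alkynyl ketone
Product: 11 (4R)‑7‑methyl‑4‑(prop‑1‑en‑2‑yl)oct‑7‑en‑1‑yne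
Conditions: Ph3PCH3Br, KOt‑Bu, THF, 0 °C to rt
Reagents that add atoms: methyltriphenylphosphonium bromide, C[P+](c1ccccc1)(c1ccccc1)c1ccccc1.[Br-]
Why: Wittig methylenation of the methyl ketone gives the terminal 1,1‑disubstituted alkene of the side chain.

Step 8
Reactants: 11 enyne
Product: 12 (4R)‑7‑methyl‑2‑methylidene‑4‑(prop‑1‑en‑2‑yl)oct‑7‑enoic acid
Conditions: Pd(OAc)2 (1 mol%), 2‑(diphenylphosphino)pyridine, MeSO3H (cat.), CO (30 bar), H2O, acetone, 50 °C
Reagents that add atoms: carbon monoxide, [C-]#[O+]; water, O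
Why: Palladium‑catalysed Markovnikov (branched‑selective) hydroxycarbonylation of a terminal alkyne with the pyridylphosphine/acid system gives the 2‑substituted acrylic acid (C4, C5=C6), the isolated 1,1‑disubstituted alkenes being far less reactive than the alkyne.

Step 9
Reactants: 6 diprenyl acetylcyclobutanone; 12 acrylic acid
Product: 14 (6R)‑1‑[(1S,3S)‑2,2‑dimethyl‑1,3‑bis(3‑methylbut‑2‑en‑1‑yl)‑4‑oxocyclobutyl]‑9‑methyl‑4‑methylidene‑6‑(prop‑1‑en‑2‑yl)dec‑9‑ene‑1,3‑dione (chelated enol in solution), via acid chloride 13 (not isolated)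
Conditions: 12, 1‑chloro‑N,N,2‑trimethylprop‑1‑en‑1‑amine, CH2Cl2, 0 °C; then 6, MgBr2·OEt2, i‑Pr2NEt, CH2Cl2, 0 °C to rt
Reagents that add atoms: none
Why: Crossed Claisen C‑acylation under soft enolisation, in which MgBr2 chelates the 1,3‑dicarbonyl unit of 6 so that the amine deprotonates the acetyl methyl group (C3) and the magnesium enolate is acylated on carbon by the acid chloride; the product stays as a magnesium chelate and C7 is not enolised.

Step 10
Reactants: 14 β‑diketone
Product: 16 (2E,6R)‑1‑[(1R,3S)‑2,2‑dimethyl‑1,3‑bis(3‑methylbut‑2‑en‑1‑yl)‑4‑oxocyclobutyl]‑3‑methoxy‑9‑methyl‑4‑methylidene‑6‑(prop‑1‑en‑2‑yl)deca‑2,9‑dien‑1‑one, via Z‑enol ether 15 (not isolated)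
Conditions: TMSCHN2, MeOH/toluene, 0 °C to rt; then PPTS (cat.), CH2Cl2, rt
Reagents that add atoms: trimethylsilyldiazomethane, C[Si](C)(C)C=[N+]=[N-]
Why: O‑Methylation of the enolised diketone by diazomethane formed in situ should occur at the less hindered C4 oxygen, and acid‑catalysed equilibration of the push–pull alkene should give the more stable E enol ether (methoxy trans to the acyl group), in which C2 and C5 are cis as ring A requires.

Step 11
Reactants: 16 E‑methoxydienone cyclobutanone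
Product: 17 (1S,5R,7R)‑4‑methoxy‑8,8‑dimethyl‑1,7‑bis(3‑methylbut‑2‑en‑1‑yl)‑5‑[(2R)‑5‑methyl‑2‑(prop‑1‑en‑2‑yl)hex‑5‑en‑1‑yl]bicyclo[3.3.1]non‑3‑ene‑2,9‑dione (same spatial arrangement as the target; 7‑prenyl cis to the C2–C4 bridge)
Conditions: [Rh(cod)Cl]2 (5 mol%), P[3,5‑(CF3)2C6H3]3 (24 mol%), 1,4‑dioxane, 130 °C, sealed tube
Reagents that add atoms: none
Why: Proposed new method: Monovalent rhodium should add oxidatively to the strained and less substituted C9–C7 bond to give a rhodacyclopentanone, the tethered C5=C6 alkene should insert into the rhodium–acyl bond with C9 bonding to the internal carbon C5, and C(sp3)–C(sp3) reductive elimination from the trivalent rhodium intermediate should then join C6 to C7, driven by release of cyclobutanone strain. The closest known reaction type is the rhodium‑catalysed intramolecular carboacylation ("cut and sew") of alkenes by cyclobutanones and benzocyclobutenones, which gives fused and bridged ketones with quaternary centres and, in the benzocyclobutenone series, already transfers the acyl group to the internal carbon of an alkene tethered next to the carbonyl; it has not been shown for a saturated, fully substituted cyclobutanone that must open at the bond remote from the tether to give a ketone‑bridged bicyclo[3.3.1]nonane. Ring A (C9, C1, C2, C3, C4, C5) closes by 6‑exo‑trig acyl‑rhodation of the 1,1‑disubstituted alkene and ring B (C5, C6, C7, C8, C1, C9) by reductive elimination from a seven‑membered rhodacycle. The new C5 stereocentre is fixed by C1, because the one‑carbon C9 bridge can span C1 and C5 on one face only, and C7 keeps its configuration because oxidative addition and reductive elimination both occur with retention at carbon. The step needs cleavage of C9–C7 in preference to C9–C1 and 6‑exo in preference to 7‑endo acyl transfer: the quaternary C1 (which in the other mode would have to form a vicinal quaternary C1–C5 bond), the reversibility of C–C oxidative addition, and the three‑atom C2–C4 tether with its E enol ether are expected to secure both.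

Step 12
Reactants: 18 3,4‑dihydroxybenzoic acid
Product: 19 tert‑butyldimethylsilyl 3,4‑bis(tert‑butyldimethylsilyloxy)benzoate
Conditions: TBSCl, imidazole, DMF, rt
Reagents that add atoms: tert‑butyldimethylsilyl chloride, CC(C)(C)[Si](C)(C)Cl
Why: Silylation of both phenols and the carboxylic acid (silyl ether and silyl ester formation) protects the catechol in a form that survives an organolithium acylation.

Step 13
Reactants: 19 tris‑silyl compound
Product: 20 3,4‑bis(tert‑butyldimethylsilyloxy)benzoyl chloride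
Conditions: (COCl)2, DMF (cat.), CH2Cl2, 0 °C to rt
Reagents that add atoms: oxalyl chloride, O=C(Cl)C(=O)Cl
Why: Vilsmeier‑type activation converts the silyl ester directly into the acid chloride under neutral conditions and leaves the aryl silyl ethers intact.

Step 14
Reactants: 17 bicyclic methyl enol ether; 20 aroyl chloride
Product: 22 (1R,5R,7R)‑3‑[3,4‑bis(tert‑butyldimethylsilyloxy)benzoyl]‑4‑methoxy‑8,8‑dimethyl‑1,7‑bis(3‑methylbut‑2‑en‑1‑yl)‑5‑[(2R)‑5‑methyl‑2‑(prop‑1‑en‑2‑yl)hex‑5‑en‑1‑yl]bicyclo[3.3.1]non‑3‑ene‑2,9‑dione, via vinyllithium 21 (not isolated)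
Conditions: 2,2,6,6‑tetramethylpiperidine, n‑BuLi, THF, −78 °C; then 20, −78 °C to −40 °C
Reagents that add atoms: none
Why: Deprotonation of the vinylogous ester at C3 (the only acidic position, both bridgeheads being quaternary) gives a vinyllithium that is acylated by the aroyl chloride, as known for bridged vinylogous esters of this class.

Step 15
Reactants: 22 protected acyl compound
Product: 23 target, (1R,5R,7R)‑3‑(3,4‑dihydroxybenzoyl)‑4‑hydroxy‑8,8‑dimethyl‑1,7‑bis(3‑methylbut‑2‑en‑1‑yl)‑5‑[(2R)‑5‑methyl‑2‑(prop‑1‑en‑2‑yl)hex‑5‑en‑1‑yl]bicyclo[3.3.1]non‑3‑ene‑2,9‑dione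
Conditions: LiOH·H2O, 1,4‑dioxane/H2O, 90 °C, degassed; then 1 M HCl, 0 °C
Reagents that add atoms: lithium hydroxide, [Li+].[OH-]
Why: Hydroxide adds to C4 of the doubly activated vinylogous ester and expels methoxide (addition–elimination), and the same conditions cleave both aryl silyl ethers; acid‑free handling avoids cyclisation of the prenyl groups and no stereocentre is affected.

Compound list
1 | (1S,5S)‑(−)‑verbenone | CC1=CC(=O)[C@H]2C[C@@H]1C2(C)C | starting material
2 | 3‑allylverbenone | CC1=C(CC=C)C(=O)[C@H]2C[C@@H]1C2(C)C | intermediate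
3 | 1‑allylchrysanthenone | CC1=CC[C@@H]2C(=O)[C@@]1(CC=C)C2(C)C | intermediate
4 | bis‑ozonide of 3 (both C=C bonds as 1,2,4‑trioxolanes) | CC12OOC(O1)C[C@@H]3C(=O)[C@@]2(CC4OOCO4)C3(C)C | intermediate
5 | 2,2'‑[(1S,3S)‑1‑acetyl‑2,2‑dimethyl‑4‑oxocyclobutane‑1,3‑diyl]diacetaldehyde | CC(=O)[C@@]1(CC=O)C(=O)[C@@H](CC=O)C1(C)C | intermediate
6 | (2S,4S)‑2‑acetyl‑3,3‑dimethyl‑2,4‑bis(3‑methylbut‑2‑en‑1‑yl)cyclobutan‑1‑one | CC(=O)[C@@]1(CC=C(C)C)C(=O)[C@@H](CC=C(C)C)C1(C)C | intermediate
7 | (+)‑limonene oxide (4R, cis/trans mixture) | CC12CC[C@H](CC1O2)C(=C)C | starting material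
8 | (4R)‑1‑methyl‑4‑(prop‑1‑en‑2‑yl)cyclohexane‑1,2‑diol | CC1(O)CC[C@H](CC1O)C(=C)C | intermediate
9 | (3R)‑6‑oxo‑3‑(prop‑1‑en‑2‑yl)heptanal | CC(=O)CC[C@H](CC=O)C(=C)C | intermediate
10 | (5R)‑5‑(prop‑1‑en‑2‑yl)oct‑7‑yn‑2‑one | CC(=O)CC[C@H](CC#C)C(=C)C | intermediate
11 | (4R)‑7‑methyl‑4‑(prop‑1‑en‑2‑yl)oct‑7‑en‑1‑yne | C=C(C)CC[C@H](CC#C)C(=C)C | intermediate
12 | (4R)‑7‑methyl‑2‑methylidene‑4‑(prop‑1‑en‑2‑yl)oct‑7‑enoic acid | C=C(C)CC[C@H](CC(=C)C(=O)O)C(=C)C | intermediate
13 | (4R)‑7‑methyl‑2‑methylidene‑4‑(prop‑1‑en‑2‑yl)oct‑7‑enoyl chloride | C=C(C)CC[C@H](CC(=C)C(=O)Cl)C(=C)C | intermediate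
14 | β‑diketone (diketo form drawn) | C=C(C)CC[C@H](CC(=C)C(=O)CC(=O)[C@@]1(CC=C(C)C)C(=O)[C@@H](CC=C(C)C)C1(C)C)C(=C)C | intermediate
15 | (2Z)‑methyl enol ether | C=C(C)CC[C@H](CC(=C)/C(OC)=C/C(=O)[C@@]1(CC=C(C)C)C(=O)[C@@H](CC=C(C)C)C1(C)C)C(=C)C | intermediate
16 | (2E)‑methyl enol ether, substrate of the key step | C=C(C)CC[C@H](CC(=C)/C(OC)=C\C(=O)[C@@]1(CC=C(C)C)C(=O)[C@@H](CC=C(C)C)C1(C)C)C(=C)C | intermediate
17 | bicyclo[3.3.1]nonane methyl enol ether | C=C(C)CC[C@H](C[C@@]12C[C@@H](CC=C(C)C)C(C)(C)[C@@](CC=C(C)C)(C(=O)C=C1OC)C2=O)C(=C)C | intermediate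
18 | 3,4‑dihydroxybenzoic acid | O=C(O)c1ccc(O)c(O)c1 | starting material
19 | tert‑butyldimethylsilyl 3,4‑bis(tert‑butyldimethylsilyloxy)benzoate | O=C(O[Si](C)(C)C(C)(C)C)c1ccc(O[Si](C)(C)C(C)(C)C)c(O[Si](C)(C)C(C)(C)C)c1 | intermediate
20 | 3,4‑bis(tert‑butyldimethylsilyloxy)benzoyl chloride | O=C(Cl)c1ccc(O[Si](C)(C)C(C)(C)C)c(O[Si](C)(C)C(C)(C)C)c1 | intermediate
21 | C3‑lithio derivative of 17 | C=C(C)CC[C@H](C[C@@]12C[C@@H](CC=C(C)C)C(C)(C)[C@@](CC=C(C)C)(C(=O)C([Li])=C1OC)C2=O)C(=C)C | intermediate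
22 | C3‑aroylated, silyl‑protected methyl enol ether | C=C(C)CC[C@H](C[C@@]12C[C@@H](CC=C(C)C)C(C)(C)[C@@](CC=C(C)C)(C(=O)C(C(=O)c3ccc(O[Si](C)(C)C(C)(C)C)c(O[Si](C)(C)C(C)(C)C)c3)=C1OC)C2=O)C(=C)C | intermediate
23 | CNP0139652.2 | C=C(C)CC[C@H](C[C@@]12C[C@@H](CC=C(C)C)C(C)(C)[C@@](CC=C(C)C)(C(=O)C(C(=O)c3ccc(O)c(O)c3)=C1O)C2=O)C(=C)C | target

Total step count: 15.
Longest linear sequence: 9 steps (steps 1–4, 9, 10, 11, 14, 15; the branch from 7 through steps 5–8 is equally long).

Steps most likely to fail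

1. Step 11. Rhodium may insert into the other acyl–carbon bond (C9–C1) and close a fused isomer. The rhodacycle may also lose CO, or undergo β‑hydride elimination at C7 to a ring‑opened dienyl aldehyde, and the 1,1‑disubstituted alkenes may isomerise at 130 °C. Fallback (sets out from 6 and 11, comes back at 17): ring B is built by two known one‑carbon diazo ring expansions and ring A by a Claisen condensation. Ethereal diazomethane in MeOH at 0 °C should expand the strained cyclobutanone 6 by migration of the less substituted C7 (retention) to the cyclopentanone F1, the new CH2 being C6. Enyne 11 is hydroborated at the alkyne (Cy2BH, THF; then NaBO3) to the aldehyde F2, oxidised (NaClO2, NaH2PO4, 2‑methyl‑2‑butene, Pinnick) to the acid F3 and esterified (TMSCHN2) to the methyl ester F4. Trifluoroacetylation (LiN(SiMe3)2, CF3CO2CH2CF3) to the α‑trifluoroacetyl ester F5 and detrifluoroacetylative Regitz diazo transfer (MsN3, Et3N) give the α‑diazo ester F6. Sc(OTf)3‑catalysed ring expansion of F1 with F6 (migration of C6, loss of dinitrogen) should give the cyclohexanone β‑keto ester F7 with C5 quaternary. KOt‑Bu‑mediated intramolecular Claisen condensation of the acetyl group onto the ester then closes ring A to the trione F8, and O‑methylation with TMSCHN2 at the less hindered C4 oxygen returns to 17. Only the diastereomer of F7 with acetyl and ester cis can cyclise.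

2. Step 4. The ylide may act as a base, causing intramolecular aldol condensation between the acetyl group and the neighbouring aldehyde or epimerisation at C7, or it may attack the strained ketone. Fallback (sets out from 1, comes back at 6): the C1 prenyl group is introduced by enolate alkylation, so only one aldehyde is ever present. Verbenone 1 is photoisomerised (350 nm, cyclohexane) to (1R,5S)‑chrysanthenone F9. Ozonolysis (O3, CH2Cl2, −78 °C) gives the ozonide F10 and, after Me2S, the acetylcyclobutanone aldehyde F11. Wittig olefination with isopropylidenetriphenylphosphorane (two equivalents, the first deprotonating the β‑diketone and so shielding both ketones) gives the monoprenyl β‑diketone F12. C‑Prenylation (K2CO3, prenyl bromide, acetone) on the face away from the C7 side chain then gives 6.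

3. Step 9. O‑Acylation, conjugate addition to the acrylic acid chloride or oxa‑Michael cyclisation of the enolised product may outrun C‑acylation, and enolisation towards C7 would erode that centre. Fallback (sets out from 12 and 6, comes back at 14): the C3–C4 bond is made by aldol addition and the ketone by oxidation. Acid 12 is reduced with AlH3 (from LiAlH4 and AlCl3, Et2O, 0 °C) to the allylic alcohol F13 and oxidised with MnO2 to the enal F14. Ketone 6 is converted with LiN(SiMe3)2 (THF, −78 °C) into its lithium enolate F15, which adds to F14 to give the β‑hydroxy ketone F16 as both carbinol epimers. Dess–Martin periodinane then gives 14.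

Further compounds
F1 | step 11 | 2‑acetyl‑3,3‑dimethyl‑2,4‑bis(3‑methylbut‑2‑en‑1‑yl)cyclopentan‑1‑one (configuration as in 6) | CC(=O)[C@@]1(CC=C(C)C)C(=O)C[C@@H](CC=C(C)C)C1(C)C
F2 | step 11 | (4R)‑7‑methyl‑4‑(prop‑1‑en‑2‑yl)oct‑7‑enal | C=C(C)CC[C@H](CCC=O)C(=C)C
F3 | step 11 | (4R)‑7‑methyl‑4‑(prop‑1‑en‑2‑yl)oct‑7‑enoic acid | C=C(C)CC[C@H](CCC(=O)O)C(=C)C
F4 | step 11 | methyl (4R)‑7‑methyl‑4‑(prop‑1‑en‑2‑yl)oct‑7‑enoate | C=C(C)CC[C@H](CCC(=O)OC)C(=C)C
F5 | step 11 | α‑trifluoroacetyl derivative of F4 | C=C(C)CC[C@H](CC(C(=O)C(F)(F)F)C(=O)OC)C(=C)C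
F6 | step 11 | methyl (4R)‑2‑diazo‑7‑methyl‑4‑(prop‑1‑en‑2‑yl)oct‑7‑enoate | C=C(C)CC[C@H](CC(=[N+]=[N-])C(=O)OC)C(=C)C
F7 | step 11 | ring B cyclohexanone β‑keto ester (acetyl and ester cis) | C=C(C)CC[C@H](C[C@]1(C(=O)OC)C[C@@H](CC=C(C)C)C(C)(C)[C@@](CC=C(C)C)(C(C)=O)C1=O)C(=C)C
F8 | step 11 | bicyclo[3.3.1]nonane‑2,4,9‑trione | C=C(C)CC[C@H](C[C@@]12C[C@@H](CC=C(C)C)C(C)(C)[C@@](CC=C(C)C)(C(=O)CC1=O)C2=O)C(=C)C
F9 | step 4 | (1R,5S)‑chrysanthenone | CC1=CC[C@@H]2C(=O)[C@H]1C2(C)C
F10 | step 4 | ozonide of F9 | CC12OOC(O1)C[C@@H]3C(=O)[C@H]2C3(C)C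
F11 | step 4 | 2‑[(1S)‑3‑acetyl‑2,2‑dimethyl‑4‑oxocyclobutyl]acetaldehyde (acetyl carbon enolisable) | CC(=O)C1C(=O)[C@@H](CC=O)C1(C)C
F12 | step 4 | (4S)‑2‑acetyl‑3,3‑dimethyl‑4‑(3‑methylbut‑2‑en‑1‑yl)cyclobutan‑1‑one | CC(=O)C1C(=O)[C@@H](CC=C(C)C)C1(C)C
F13 | step 9 | (4R)‑7‑methyl‑2‑methylidene‑4‑(prop‑1‑en‑2‑yl)oct‑7‑en‑1‑ol | C=C(C)CC[C@H](CC(=C)CO)C(=C)C
F14 | step 9 | (4R)‑7‑methyl‑2‑methylidene‑4‑(prop‑1‑en‑2‑yl)oct‑7‑enal | C=C(C)CC[C@H](CC(=C)C=O)C(=C)C
F15 | step 9 | lithium enolate of 6 (acetyl side) | [Li]OC(=C)[C@@]1(CC=C(C)C)C(=O)[C@@H](CC=C(C)C)C1(C)C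
F16 | step 9 | β‑hydroxy ketone (aldol adduct, carbinol epimers) | C=C(C)CC[C@H](CC(=C)C(O)CC(=O)[C@@]1(CC=C(C)C)C(=O)[C@@H](CC=C(C)C)C1(C)C)C(=C)C
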